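**Plan**
Retrosynthetic cuts: the 5'-O–acyl ester bond, the C1'–C(=O) bond to the cinnamoyl chain, then in ring A the C1'–C6' bond (ring expansion) and the C2'–C3' bond (vinyl–squarate union).
Enabling feature: ring A (chalcone numbering, C1' bears the ketone) has five adjacent oxygens on C2'–C6' and one carbon substituent; C3', C4', C5', C6' with their oxygens are the four carbons of a squarate, and C2'(O)–C1'(H) is a 1-alkoxyvinyl unit.
Forward: 1-tert-butoxyvinyllithium adds to di-tert-butyl squarate and the alkoxide is methylated (3'-OMe); thermal 4π opening and 6π closure then form ring A, the only ring made (ring B arrives with cinnamaldehyde).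
Chain assembly: 6'-O-methylation, lithiation at C1', addition to (E)-cinnamaldehyde and oxidation give the chalcone; the tert-butyl groups are then removed, 4'-OH is protected as a PMB ether, 5'-OH is acylated and the PMB group is removed.
Stereochemistry: the single stereocentre is bought as (S)-2-methylbutanoic acid and attached in the penultimate step without epimerisation; the E-alkene comes from (E)-cinnamaldehyde.

Key step: step 2

Remark: tert-butyl vinyl ether is assumed to undergo α-lithiation with t-BuLi in the same way as methyl and ethyl vinyl ether; primed locants are chalcone locants throughout.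

**Step 1**
Reactants: 1 tert-butyl vinyl ether; 2 di-tert-butyl squarate
Product: 5 2,3-di-tert-butoxy-4-(1-tert-butoxyethenyl)-4-methoxycyclobut-2-en-1-one (racemic), via 1-tert-butoxyethenyllithium 3 (not isolated), via lithium alkoxide 4 (not isolated)
Conditions: 1 (1.5 equiv), t-BuLi (1.2 equiv), THF, −78 → 0 °C; then 2, THF, −78 °C; then MeOTf, −78 → 0 °C; NaHCO3 aq work-up, Et3N-deactivated silica
Reagents that add atoms: methyl trifluoromethanesulfonate, COS(=O)(=O)C(F)(F)F
Why: α-Lithiation of an alkyl vinyl ether, 1,2-addition of the vinyllithium to one of the two equivalent carbonyls of a dialkyl squarate and O-methylation of the tertiary lithium alkoxide by methyl triflate are standard squarate chemistry, and the new quaternary stereocentre forms as a racemate that step 2 erases.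

**Step 2**
Reactants: 5 2,3-di-tert-butoxy-4-(1-tert-butoxyethenyl)-4-methoxycyclobut-2-en-1-one
Product: 8 2,3,5-tri-tert-butoxy-4-methoxyphenol, via dienylketene 6 (not isolated), via cyclohexadienone 7 (not isolated)
Conditions: degassed toluene, 110 °C, argon, base-washed glassware
Reagents that add atoms: none
Why: Heating should open the C1–C4 bond (carbonyl carbon to sp3 carbon) of the cyclobutenone by a thermally allowed conrotatory 4π electrocyclic reaction to give the (Z)-dienylketene 6, whose ketene carbon and terminal vinyl CH2 then join to give cyclohexa-2,4-dienone 7, and enolisation of its CH2–C=O unit delivers phenol 8. The closest known reaction type is the thermal ring expansion of squarate-derived 4-alkenyl-4-alkoxy- or 4-hydroxycyclobutenones to highly oxygenated phenols and hydroquinones (Moore rearrangement). Ring A closes by a disrotatory 6π electrocyclisation that forms the C1'–C6' bond. No stereocentre is created and the one in 5 disappears. The step needs the alkoxyvinyl group to rotate inward so that it lies cis to the ketene; the methoxy donor on the same sp3 carbon prefers outward rotation and so secures this, and because ring opening is reversible a wrongly configured ketene can return to 5. Regiochemistry is not in question, since only the bond between the carbonyl and the sp3 carbon can open and the squarate core was symmetric.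

**Step 3**
Reactants: 8 2,3,5-tri-tert-butoxy-4-methoxyphenol
Product: 9 1,3,4-tri-tert-butoxy-2,5-dimethoxybenzene
Conditions: MeI, K2CO3, DMF, rt, argon
Reagents that add atoms: iodomethane, CI
Why: Williamson O-methylation of the phenol under mildly basic conditions, which the acid-labile tert-butyl ethers tolerate, fixes the future 6'-OMe.

**Step 4**
Reactants: 9 1,3,4-tri-tert-butoxy-2,5-dimethoxybenzene; 10 (E)-cinnamaldehyde
Product: 12 (2E)-1-(2,4,5-tri-tert-butoxy-3,6-dimethoxyphenyl)-3-phenylprop-2-en-1-ol (racemic), via aryllithium 11 (not isolated)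
Conditions: s-BuLi, TMEDA, THF, −78 → −20 °C; then 10, −78 → 0 °C; H2O quench; crude carbinol used directly
Reagents that add atoms: none
Why: Directed ortho-lithiation takes place at the only ring C–H, which is flanked by two alkoxy groups as in 1,3-dialkoxybenzenes, and the aryllithium then adds 1,2 to the non-enolisable enal; the carbinol centre is racemic and is oxidised away in step 5.

**Step 5**
Reactants: 12 (2E)-1-(2,4,5-tri-tert-butoxy-3,6-dimethoxyphenyl)-3-phenylprop-2-en-1-ol
Product: 13 (2E)-1-(2,4,5-tri-tert-butoxy-3,6-dimethoxyphenyl)-3-phenylprop-2-en-1-one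
Conditions: activated MnO2 (excess), CH2Cl2, rt, dark
Reagents that add atoms: none
Why: MnO2 oxidises the doubly activated (allylic and benzylic) secondary alcohol to the enone under neutral conditions that leave the tert-butyl ethers and the E-alkene untouched.

**Step 6**
Reactants: 13 (2E)-1-(2,4,5-tri-tert-butoxy-3,6-dimethoxyphenyl)-3-phenylprop-2-en-1-one
Product: 14 (2E)-1-(2,4,5-trihydroxy-3,6-dimethoxyphenyl)-3-phenylprop-2-en-1-one
Conditions: TFA/CH2Cl2 (1:4), 0 °C → rt, argon; evaporated and used without exposure to air
Reagents that add atoms: none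
Why: Acidolysis of aryl tert-butyl ethers with loss of isobutene frees the 2'-, 4'- and 5'-hydroxyls while the methyl ethers stay, and because ring A is fully substituted no ring tert-butylation can occur; low temperature and short contact should keep the 2'-hydroxychalcone from closing to a flavanone.

**Step 7**
Reactants: 14 (2E)-1-(2,4,5-trihydroxy-3,6-dimethoxyphenyl)-3-phenylprop-2-en-1-one
Product: 15 (2E)-1-{2,5-dihydroxy-3,6-dimethoxy-4-[(4-methoxybenzyl)oxy]phenyl}-3-phenylprop-2-en-1-one
Conditions: PMBCl (1.05 equiv), NaHCO3, NaI (cat.), DMF, rt → 40 °C, argon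
Reagents that add atoms: 4-methoxybenzyl chloride, COc1ccc(CCl)cc1
Why: Regioselective Williamson etherification, in which the weak base ionises only the most acidic phenol, the 4'-OH para to the ketone (the selectivity known for 3,4-dihydroxybenzaldehyde and 2,4-dihydroxyacetophenones), while the 2'-OH is tied up in a hydrogen bond to the carbonyl and the 5'-OH is meta to it.

**Step 8**
Reactants: 15 (2E)-1-{2,5-dihydroxy-3,6-dimethoxy-4-[(4-methoxybenzyl)oxy]phenyl}-3-phenylprop-2-en-1-one; 16 (S)-2-methylbutanoic acid
Product: 17 4-hydroxy-3,6-dimethoxy-2-[(4-methoxybenzyl)oxy]-5-[(2E)-3-phenylprop-2-enoyl]phenyl (2S)-2-methylbutanoate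
Conditions: 16 (1.1 equiv), DCC, DMAP (cat.), CH2Cl2, 0 °C → rt, argon
Reagents that add atoms: none
Why: Steglich esterification acylates the only non-chelated phenol left, the 5'-OH, the hydrogen-bonded 2'-OH being far less nucleophilic; the stereocentre is carried in unchanged from 16, and low temperature with only catalytic DMAP guards against epimerisation.

**Step 9**
Reactants: 17 4-hydroxy-3,6-dimethoxy-2-[(4-methoxybenzyl)oxy]-5-[(2E)-3-phenylprop-2-enoyl]phenyl (2S)-2-methylbutanoate
Product: 18 2,4-dihydroxy-3,6-dimethoxy-5-[(2E)-3-phenylprop-2-enoyl]phenyl (2S)-2-methylbutanoate (CNP0237988.1)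
Conditions: TFA, pentamethylbenzene, CH2Cl2, 0 °C
Reagents that add atoms: none
Why: Acidolysis of an aryl 4-methoxybenzyl ether with a cation scavenger is standard, and the aryl ester, the methyl ethers, the enone and the α-stereocentre tolerate brief anhydrous acid; the freed 4'-OH is the more acidic of the two neighbouring oxygens, so acyl transfer away from O-5' is not favoured.

**Compound list**
1 | tert-butyl vinyl ether | C=COC(C)(C)C | starting material
2 | di-tert-butyl squarate (3,4-di-tert-butoxycyclobut-3-ene-1,2-dione) | CC(C)(C)OC1=C(OC(C)(C)C)C(=O)C1=O | starting material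
3 | 1-tert-butoxyethenyllithium | [Li]C(=C)OC(C)(C)C | intermediate
4 | lithium 2,3-di-tert-butoxy-1-(1-tert-butoxyethenyl)-4-oxocyclobut-2-en-1-olate (racemic) | [Li+].[O-]C1(C(=C)OC(C)(C)C)C(=O)C(OC(C)(C)C)=C1OC(C)(C)C | intermediate
5 | 2,3-di-tert-butoxy-4-(1-tert-butoxyethenyl)-4-methoxycyclobut-2-en-1-one (racemic) | C=C(OC(C)(C)C)C1(OC)C(=O)C(OC(C)(C)C)=C1OC(C)(C)C | intermediate
6 | (3Z)-2,3,5-tri-tert-butoxy-4-methoxyhexa-1,3,5-trien-1-one (dienylketene) | O=C=C(OC(C)(C)C)/C(OC(C)(C)C)=C(/OC)C(=C)OC(C)(C)C | intermediate
7 | 2,3,5-tri-tert-butoxy-4-methoxycyclohexa-2,4-dien-1-one | O=C1CC(OC(C)(C)C)=C(OC)C(OC(C)(C)C)=C1OC(C)(C)C | intermediate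
8 | 2,3,5-tri-tert-butoxy-4-methoxyphenol | CC(C)(C)Oc1cc(O)c(OC(C)(C)C)c(OC(C)(C)C)c1OC | intermediate
9 | 1,3,4-tri-tert-butoxy-2,5-dimethoxybenzene | COc1cc(OC(C)(C)C)c(OC)c(OC(C)(C)C)c1OC(C)(C)C | intermediate
10 | (E)-cinnamaldehyde | O=C/C=C/c1ccccc1 | starting material
11 | (2,4,5-tri-tert-butoxy-3,6-dimethoxyphenyl)lithium | [Li]c1c(OC)c(OC(C)(C)C)c(OC(C)(C)C)c(OC)c1OC(C)(C)C | intermediate
12 | (2E)-1-(2,4,5-tri-tert-butoxy-3,6-dimethoxyphenyl)-3-phenylprop-2-en-1-ol (racemic) | OC(/C=C/c1ccccc1)c1c(OC)c(OC(C)(C)C)c(OC(C)(C)C)c(OC)c1OC(C)(C)C | intermediate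
13 | (2E)-1-(2,4,5-tri-tert-butoxy-3,6-dimethoxyphenyl)-3-phenylprop-2-en-1-one | O=C(/C=C/c1ccccc1)c1c(OC)c(OC(C)(C)C)c(OC(C)(C)C)c(OC)c1OC(C)(C)C | intermediate
14 | (2E)-1-(2,4,5-trihydroxy-3,6-dimethoxyphenyl)-3-phenylprop-2-en-1-one | O=C(/C=C/c1ccccc1)c1c(OC)c(O)c(O)c(OC)c1O | intermediate
15 | (2E)-1-{2,5-dihydroxy-3,6-dimethoxy-4-[(4-methoxybenzyl)oxy]phenyl}-3-phenylprop-2-en-1-one | O=C(/C=C/c1ccccc1)c1c(OC)c(O)c(OCc2ccc(OC)cc2)c(OC)c1O | intermediate
16 | (S)-2-methylbutanoic acid | CC[C@H](C)C(=O)O | starting material
17 | 4-hydroxy-3,6-dimethoxy-2-[(4-methoxybenzyl)oxy]-5-[(2E)-3-phenylprop-2-enoyl]phenyl (2S)-2-methylbutanoate | CC[C@H](C)C(=O)Oc1c(OCc2ccc(OC)cc2)c(OC)c(O)c(C(=O)/C=C/c2ccccc2)c1OC | intermediate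
18 | 2,4-dihydroxy-3,6-dimethoxy-5-[(2E)-3-phenylprop-2-enoyl]phenyl (2S)-2-methylbutanoate (CNP0237988.1) | CC[C@H](C)C(=O)Oc1c(O)c(OC)c(O)c(C(=O)/C=C/c2ccccc2)c1OC | target

**Step count**
Total steps: 9. Longest linear sequence: 9 steps (1 and 2 to 18); 10 and 16 enter as purchased materials.

**Steps most likely to fail**

Step 7. The alkylation may spread from the 4'- to the 5'-oxygen or go twice, and the hydroquinone-type triol may oxidise to a quinone under base. The fallback sets out from 14 and avoids selective protection. Both non-chelated hydroxyls would be esterified with 16 (2.2 equiv, DCC, catalytic DMAP, CH2Cl2, 0 °C) to give 4-hydroxy-3,6-dimethoxy-5-[(2E)-3-phenylprop-2-enoyl]benzene-1,2-diyl bis[(2S)-2-methylbutanoate] F1. The 4'-ester, being the ester of the most acidic phenol (para to the ketone), should then be cleaved selectively by imidazole in aqueous 1,4-dioxane at rt to 40 °C, the method used to remove acyl groups para to a carbonyl in polyacylated flavonoids. Any acyl transfer between the neighbouring oxygens favours the 5'-ester. This comes back to the route at 18, bypassing 15 and 17.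

Step 1. O-Methylation of the hindered tertiary lithium alkoxide may be incomplete, and the tert-butyl enol ether may hydrolyse during isolation of the methyl ether. The fallback sets out from alkoxide 4, which would be quenched with water at −78 °C to give 2,3-di-tert-butoxy-4-(1-tert-butoxyethenyl)-4-hydroxycyclobut-2-en-1-one F2. Heating F2 in degassed toluene at 110 °C applies the same 4π opening and 6π closure to the classical 4-hydroxy substrate and should give 2,3,5-tri-tert-butoxybenzene-1,4-diol F3. Without exposure to air, both hydroxyls of F3 would be methylated (MeI, K2CO3, DMF, argon); since O-3' and O-6' are both methyl ethers in the target, this comes back to the route at 9, bypassing 5 and 8.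

Step 4. Deprotonation at C1' may be slow or incomplete because the bulky tert-butoxy group directs poorly, and the strong base may instead eliminate isobutene from a tert-butyl ether. The fallback sets out from 9 and replaces deprotonation by halogen–metal exchange. N-Bromosuccinimide in MeCN at 0 °C should brominate the only free ring position to give 1-bromo-2,4,5-tri-tert-butoxy-3,6-dimethoxybenzene F4. Bromine–lithium exchange with n-BuLi in THF at −78 °C then gives the aryllithium and comes back to the route at 11, which adds to 10 as before.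

**Further compounds**
F1 | step 7 | 4-hydroxy-3,6-dimethoxy-5-[(2E)-3-phenylprop-2-enoyl]benzene-1,2-diyl bis[(2S)-2-methylbutanoate] | CC[C@H](C)C(=O)Oc1c(OC(=O)[C@@H](C)CC)c(OC)c(O)c(C(=O)/C=C/c2ccccc2)c1OC
F2 | step 1 | 2,3-di-tert-butoxy-4-(1-tert-butoxyethenyl)-4-hydroxycyclobut-2-en-1-one (racemic) | C=C(OC(C)(C)C)C1(O)C(=O)C(OC(C)(C)C)=C1OC(C)(C)C
F3 | step 1 | 2,3,5-tri-tert-butoxybenzene-1,4-diol | CC(C)(C)Oc1cc(O)c(OC(C)(C)C)c(OC(C)(C)C)c1O
F4 | step 4 | 1-bromo-2,4,5-tri-tert-butoxy-3,6-dimethoxybenzene | COc1c(Br)c(OC(C)(C)C)c(OC)c(OC(C)(C)C)c1OC(C)(C)C
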